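Take late times first. Solid substrate dissolves to starting material, which takes dissolved gas to form target, and target takes dissolved gas onward to over-reacted product. With no solid feeding the solution, target has no source while the held gas can still consume it, so this extreme reads zero.

| flask | solid substrate | gas phase | remark | time |
|---|---|---|---|---|
| teal | 0.50 M | 34 mM (held) | the very flask that is asked about, followed so far |  |
| green | 0.34 M | 34 mM (held) | run made earlier |  |
| flask | 0.50 M | 34 mM (held) |  | 30 min |

| run | time / min | target / % |
|---|---|---|
| teal | 0.667 | 0 |
| teal | 1.33 | 3.7 |
| teal | 2.00 | 1.4 |
| teal | 2.50 | 0.7 |
| green | 5.00 | 7.5 |
| green | 10.0 | 8.9 |
| green | 15.0 | 12.1 |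
| green | 20.0 | 11.6 |

(scatter of a reading: 1 percentage point)

- solid, in amounts per volume of the solution: solid substrate
- at the start none of the gas is dissolved
- on the list of suspects stand: gas phase <-> dissolved gas; starting material + dissolved gas -> target; dissolved gas + target -> over-reacted product; dissolved gas + target -> over-reaction product; dissolved gas -> decomposed reagent; solid substrate <-> starting material
- at the start none of the solid substrate is in solution

- how much target there is at 30 min, in percent of the solid substrate charged
- the change that raises the amount of target at 30 min, in percent of the solid substrate charged most ("none" if none brings more than 2 percentage points) (elm / larch / birch / alder / none)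
- amount of target at 30 min, in percent of the solid substrate charged, after larch

- elm: doubling the solubility of the solid substrate, all else as stated
- larch: doubling the dissolution coefficient of the solid substrate, all else as stated
- birch: doubling the saturation concentration of gas phase, all else as stated
- alder: doubling the transfer coefficient of the gas phase, all else as stated

The opposite extreme is solid that never ends. Formation and over-reaction then balance in a quasi-steady state, and target stands at a concentration c_P that does not depend on the charge. The last two green readings give c_P = 40.3 mM. The teal readings end at 2.50 min, too early to show this level.

Which extreme holds depends on the solid's lifetime τ, the charge divided by the supply s, the rate at which solid dissolves, taken as independent of the charge while solid remains. Control passes from the plateau to decay where τ crosses the reading time. The green readings still stand level at 20.0 min; read as solid still present then, they give an estimated ceiling on s, the green charge over that time, s_max = 17.0 mM min⁻¹. On this estimate the teal flask's solid lasts 29.4 min or longer, close to 30 min. It sits on the plateau side, and c_P over 0.50 M gives 8.06%. Faster dissolving may lift c_P but shortens τ, so this reckoning leaves the ranking open.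

The forecast gave 8.5%, elm and 10%, holding that “Doubling solubility should nearly double the plateau”. The flask gives 8.41%; larch is best at 2.9 percentage points, elm brings −2 points, and larch ends at 11.3%.

    gas phase ⇌ dissolved gas, rate k1*(csat - [dissolved gas]) (kL = 0.250 s⁻¹)
    starting material + dissolved gas → target (k = 0.150 M⁻¹ s⁻¹)
    dissolved gas + target → over-reacted product (k = 0.130 M⁻¹ s⁻¹)
    dissolved gas + target → over-reaction product (k = 0.00680 M⁻¹ s⁻¹)
    dissolved gas → decomposed reagent (k = 0.00690 s⁻¹)
    solid substrate ⇌ starting material, rate k6*(cs6 - [starting material]) while solid is left; crystals form when [starting material] > cs6 (solubility = 0.160 M, k = 0.00150 s⁻¹)

By 30 min, 67.6% of the flask's solid substrate has left the solid, an average supply s of 11.3 mM min⁻¹, below s_max, so τ reckons at 44.2 min. The flask's target stays low in part because of the step from dissolved gas and target to over-reacted product: the run without that step holds 50.5% against 8.41%. The same s gives the 0.30 M neighbour a τ of 26.5 min, short of 30 min, and that flask holds 0% solid substrate and 10.6% target, under the 13.4% from c_P.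

(Readings and results are calculated for an exercise; noise was put on by code.)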